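The route rests on the biaryl bond between C6 of ring A of the flavanone and C3' of ring B of the flavone. C6 sits between the C5 hydroxyl and the C7 oxygen and is the central carbon of a masked β-dicarbonyl unit. C3' sits ortho to the 4'-methoxy group. Both carbons are donors, so C3' is reversed in polarity as an aryllead triacetate. In one operation the only free phenol (O5) of an enantiopure flavanone binds tetravalent lead and passes the whole flavone aryl group to C6 by ligand coupling, with no halogen or metal on ring A. The precursors are the 3'-stannyl flavone 5 and (S)-7-O-benzylisosakuranetin 9.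

Key step: step 6

Assumptions: 1, 2, 6, 8 and 10 are catalogue chemicals; rotation about the new biaryl axis (ortho groups OH, OH or OBn, OMe, H) is taken as free at room temperature, so C2 is the only stereo-element; the sense of induction in step 5 follows the quadrant model of the Hayashi–Miyaura reaction, and the (R)-ligand would be used if the model did not carry over to chromones.

Step 1
Reactants: 1 1-[2,4-bis(benzyloxy)-6-hydroxyphenyl]ethan-1-one; 2 3-iodo-4-methoxybenzaldehyde
Product: 3 (E)-1-[2,4-bis(benzyloxy)-6-hydroxyphenyl]-3-(3-iodo-4-methoxyphenyl)prop-2-en-1-one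
Conditions: KOH (aq), EtOH, rt
Reagents that add atoms: none
Why: Claisen–Schmidt condensation, in which the methyl ketone enolate adds to the non-enolisable aldehyde and E1cB loss of water should give the conjugated E-enone, while the aryl iodide and benzyl ethers are inert to KOH.

Step 2
Reactants: 3 (E)-chalcone
Product: 4 5,7-bis(benzyloxy)-2-(3-iodo-4-methoxyphenyl)-4H-chromen-4-one
Conditions: I2 (10 mol%), DMSO, 130 °C
Reagents that add atoms: none
Why: Iodine/DMSO oxidative cyclisation of a 2'-hydroxychalcone (oxa-Michael closure, α-iodination, loss of HI, reoxidation of HI by DMSO), in which only the single free phenol can close ring C.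

Step 3
Reactants: 4 3'-iodoflavone
Product: 5 5,7-bis(benzyloxy)-2-[4-methoxy-3-(tributylstannyl)phenyl]-4H-chromen-4-one
Conditions: (Bu3Sn)2, Pd(PPh3)4 (5 mol%), toluene, 110 °C
Reagents that add atoms: hexabutylditin, CCCC[Sn](CCCC)(CCCC)[Sn](CCCC)(CCCC)CCCC
Why: Palladium-catalysed stannylation of an aryl iodide with a distannane (oxidative addition to zerovalent palladium, Sn–Sn transmetalation, reductive elimination) runs under neutral conditions that leave the chromenone and the benzyl ethers untouched.

Step 4
Reactants: 6 5,7-dihydroxy-4H-chromen-4-one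
Product: 7 7-(benzyloxy)-5-hydroxy-4H-chromen-4-one
Conditions: BnBr (1.05 equiv), K2CO3, acetone, reflux
Reagents that add atoms: benzyl bromide, BrCc1ccccc1
Why: Williamson etherification, selective for O7 because the 7-OH is the more acidic phenol and the 5-OH is held in a hydrogen bond to C4=O.

Step 5
Reactants: 7 7-(benzyloxy)-5-hydroxy-4H-chromen-4-one; 8 (4-methoxyphenyl)boronic acid
Product: 9 (2S)-7-(benzyloxy)-5-hydroxy-2-(4-methoxyphenyl)chroman-4-one
Conditions: [Rh(OH)(cod)]2 (1.5 mol%), (S)-MeO-F12-BIPHEP [(S)-2,2'-bis{bis(3,4,5-trifluorophenyl)phosphino}-6,6'-dimethoxybiphenyl, 3.3 mol%], toluene/H2O, 25 °C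
Reagents that add atoms: none
Why: Hayashi–Miyaura asymmetric 1,4-addition, known for chromones, in which the aryl–rhodium species carrying the (S)-biaryl diphosphine should carbometalate C2=C3 from the face that turns cyclohexenone into (S)-3-arylcyclohexanones, which corresponds to 2S here, and the base-free medium at room temperature avoids retro-oxa-Michael racemisation.

Step 6
Reactants: 5 3'-stannyl flavone; 9 (2S)-7-(benzyloxy)-5-hydroxy-2-(4-methoxyphenyl)chroman-4-one; 10 lead tetraacetate
Product: 13 (2S)-7-(benzyloxy)-6-{5-[5,7-bis(benzyloxy)-4-oxo-4H-chromen-2-yl]-2-methoxyphenyl}-5-hydroxy-2-(4-methoxyphenyl)chroman-4-one, via flavone aryllead triacetate 11 (not isolated), via aryloxylead diacetate 12 (not isolated)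
Conditions: 5 (1.15 equiv), Pb(OAc)4 (1.1 equiv), Hg(OAc)2 (10 mol%), CHCl3, 40 °C; then 9 (1.0 equiv), pyridine (3.3 equiv), 40 to 60 °C
Reagents that add atoms: none
Why: Mercury-catalysed tin–lead exchange turns the C3'–Sn bond of 5 into the C3'–Pb bond of 11 and so reverses the polarity of this anisole ortho carbon. The C5 phenol of 9, the only free OH in either partner, should displace one acetate on tetravalent lead with pyridine as base and ligand to give 12, after which the aryl group passes from lead to the ortho carbon C6 by ligand coupling with loss of Pb(OAc)2, and tautomerisation restores aromatic ring A. The closest known reaction type is the Pinhey arylation, the ortho C-arylation of electron-rich phenols such as 3,5-dialkoxyphenols and of enolised β-dicarbonyl compounds such as 4-hydroxycoumarins by aryllead triacetates, which tolerates crowded biaryl bonds and ortho-methoxy aryllead reagents. The step needs C6 over C8 and C over O selectivity: delivery from O5-bound lead reaches only the two ortho carbons, C4a is a fully substituted ring-fusion carbon that could not rearomatise, C8 is para and out of reach, and O7 is benzylated so that no second anchor exists. No ring is closed and no stereocentre is made, and C2 should keep its S configuration because the pyridine/acetic acid medium is too weakly basic for enolisation and retro-oxa-Michael opening of ring C. The slight deficit of Pb(OAc)4 against 5 keeps free oxidant away from the phenol and from C3 of the flavanone.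

Step 7
Reactants: 13 tri-O-benzyl biflavonoid
Product: 14 (2S)-6-[5-(5,7-dihydroxy-4-oxo-4H-chromen-2-yl)-2-methoxyphenyl]-5,7-dihydroxy-2-(4-methoxyphenyl)chroman-4-one (target)
Conditions: H2 (1 atm), 10% Pd/C, THF/MeOH, rt
Reagents that add atoms: none
Why: Catalytic hydrogenolysis should cleave the three aryl benzyl ethers under neutral conditions that leave the methyl ethers, the flavone C2=C3 bond and both carbonyl groups intact and give no base-induced racemisation at C2.

Compound list
1 | 1-[2,4-bis(benzyloxy)-6-hydroxyphenyl]ethan-1-one | CC(=O)c1c(O)cc(OCc2ccccc2)cc1OCc1ccccc1 | starting material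
2 | 3-iodo-4-methoxybenzaldehyde | COc1ccc(C=O)cc1I | starting material
3 | (E)-1-[2,4-bis(benzyloxy)-6-hydroxyphenyl]-3-(3-iodo-4-methoxyphenyl)prop-2-en-1-one | COc1ccc(/C=C/C(=O)c2c(O)cc(OCc3ccccc3)cc2OCc2ccccc2)cc1I | intermediate
4 | 5,7-bis(benzyloxy)-2-(3-iodo-4-methoxyphenyl)-4H-chromen-4-one | COc1ccc(-c2cc(=O)c3c(OCc4ccccc4)cc(OCc4ccccc4)cc3o2)cc1I | intermediate
5 | 5,7-bis(benzyloxy)-2-[4-methoxy-3-(tributylstannyl)phenyl]-4H-chromen-4-one | COc1ccc(-c2cc(=O)c3c(OCc4ccccc4)cc(OCc4ccccc4)cc3o2)cc1[Sn](CCCC)(CCCC)CCCC | intermediate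
6 | 5,7-dihydroxy-4H-chromen-4-one | O=c1ccoc2cc(O)cc(O)c12 | starting material
7 | 7-(benzyloxy)-5-hydroxy-4H-chromen-4-one | O=c1ccoc2cc(OCc3ccccc3)cc(O)c12 | intermediate
8 | (4-methoxyphenyl)boronic acid | COc1ccc(B(O)O)cc1 | starting material
9 | (2S)-7-(benzyloxy)-5-hydroxy-2-(4-methoxyphenyl)chroman-4-one | COc1ccc([C@@H]2CC(=O)c3c(O)cc(OCc4ccccc4)cc3O2)cc1 | intermediate
10 | lead tetraacetate | CC(=O)O[Pb](OC(C)=O)(OC(C)=O)OC(C)=O | starting material
11 | {5-[5,7-bis(benzyloxy)-4-oxo-4H-chromen-2-yl]-2-methoxyphenyl}lead triacetate (not isolated) | COc1ccc(-c2cc(=O)c3c(OCc4ccccc4)cc(OCc4ccccc4)cc3o2)cc1[Pb](OC(C)=O)(OC(C)=O)OC(C)=O | intermediate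
12 | aryl(aryloxy)lead diacetate, with lead bound to C3' of the flavone and to O5 of the (2S)-flavanone (not isolated) | COc1ccc([C@@H]2CC(=O)c3c(O[Pb](OC(C)=O)(OC(C)=O)c4cc(-c5cc(=O)c6c(OCc7ccccc7)cc(OCc7ccccc7)cc6o5)ccc4OC)cc(OCc4ccccc4)cc3O2)cc1 | intermediate
13 | (2S)-7-(benzyloxy)-6-{5-[5,7-bis(benzyloxy)-4-oxo-4H-chromen-2-yl]-2-methoxyphenyl}-5-hydroxy-2-(4-methoxyphenyl)chroman-4-one | COc1ccc([C@@H]2CC(=O)c3c(cc(OCc4ccccc4)c(-c4cc(-c5cc(=O)c6c(OCc7ccccc7)cc(OCc7ccccc7)cc6o5)ccc4OC)c3O)O2)cc1 | intermediate
14 | (2S)-6-[5-(5,7-dihydroxy-4-oxo-4H-chromen-2-yl)-2-methoxyphenyl]-5,7-dihydroxy-2-(4-methoxyphenyl)chroman-4-one | COc1ccc([C@@H]2CC(=O)c3c(cc(O)c(-c4cc(-c5cc(=O)c6c(O)cc(O)cc6o5)ccc4OC)c3O)O2)cc1 | target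

Total step count: 7. Longest linear sequence: 5 (steps 1, 2, 3, 6, 7). The second branch (steps 4, 5) joins at step 6.

Steps most likely to fail

Step 6.
- **What may go wrong:** The hydrogen-bonded C5 phenol is deactivated by the acyl group and may bind lead too slowly. The aryllead reagent would then decay by protodeplumbation or acetoxylation. The flavanone may also partly racemise during the long warm reaction.
- **Fallback:** Cross-coupling of two prefunctionalised partners at the achiral chromone stage, with the stereocentre set afterwards. It sets out from 7 and 5.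
  - Compound 7 is iodinated ortho to the free 5-OH (benzyltrimethylammonium dichloroiodate, CaCO3, CH2Cl2/MeOH, rt) to give 7-(benzyloxy)-5-hydroxy-6-iodo-4H-chromen-4-one F1.
  - Stille coupling of F1 with 5 (Pd(PPh3)4, CuI, CsF, DMF, 45 °C) should give the chromone–flavone biaryl 7-(benzyloxy)-6-{5-[5,7-bis(benzyloxy)-4-oxo-4H-chromen-2-yl]-2-methoxyphenyl}-5-hydroxy-4H-chromen-4-one F2.
  - Hayashi–Miyaura addition of 8 under the conditions of step 5 should occur only at the 2-unsubstituted chromone, because the flavone enone is β,β-disubstituted.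
  - The fallback comes back to the route at 13.

Step 5.
- **What may go wrong:** The electron-rich, hydrogen-bonded chromone may take up the aryl–rhodium species too slowly, so that protodeboronation of 8 wins. The facial selectivity may also fall short.
- **Fallback:** Ring C is built by oxa-Michael closure of a chalcone, and the enantiomer is obtained by resolution instead of catalysis. It sets out from 1.
  - Claisen–Schmidt condensation with 4-methoxybenzaldehyde (KOH, EtOH) gives (E)-1-[2,4-bis(benzyloxy)-6-hydroxyphenyl]-3-(4-methoxyphenyl)prop-2-en-1-one F3.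
  - NaOAc in refluxing EtOH closes it to racemic 5,7-bis(benzyloxy)-2-(4-methoxyphenyl)chroman-4-one F4.
  - BCl3 (1 equiv, CH2Cl2, −78 °C) removes only the benzyl group at O5, which is chelated to C4=O. This gives racemic 7-(benzyloxy)-5-hydroxy-2-(4-methoxyphenyl)chroman-4-one F5.
  - Preparative HPLC on a polysaccharide carbamate phase separates 9 from (2R)-7-(benzyloxy)-5-hydroxy-2-(4-methoxyphenyl)chroman-4-one F6. F6 is racemised with a trace of base through the open chalcone and recycled.
  - The fallback comes back to the route at 9.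

Step 7.
- **What may go wrong:** Over-reduction may occur, either as saturation of the flavone C2=C3 bond or as hydrogenolysis of the benzylic C2–O1 bond of the flavanone. Traces of tin, lead or mercury may poison the catalyst.
- **Fallback:** Non-reductive ether cleavage by a Lewis acid with a cation scavenger. It sets out from 13.
  - BCl3 and pentamethylbenzene in CH2Cl2 at −78 °C should ionise the three benzyl ethers and trap the benzyl cations by Friedel–Crafts alkylation of the scavenger.
  - The two methyl ethers should stay, because neither is chelated to a carbonyl group.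
  - The fallback comes back to the route at 14 with no new compound on the way.

Further compounds
F1 | step 6 | 7-(benzyloxy)-5-hydroxy-6-iodo-4H-chromen-4-one | O=c1ccoc2cc(OCc3ccccc3)c(I)c(O)c12
F2 | step 6 | 7-(benzyloxy)-6-{5-[5,7-bis(benzyloxy)-4-oxo-4H-chromen-2-yl]-2-methoxyphenyl}-5-hydroxy-4H-chromen-4-one | COc1ccc(-c2cc(=O)c3c(OCc4ccccc4)cc(OCc4ccccc4)cc3o2)cc1-c1c(OCc2ccccc2)cc2occc(=O)c2c1O
F3 | step 5 | (E)-1-[2,4-bis(benzyloxy)-6-hydroxyphenyl]-3-(4-methoxyphenyl)prop-2-en-1-one | COc1ccc(/C=C/C(=O)c2c(O)cc(OCc3ccccc3)cc2OCc2ccccc2)cc1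
F4 | step 5 | racemic 5,7-bis(benzyloxy)-2-(4-methoxyphenyl)chroman-4-one | COc1ccc(C2CC(=O)c3c(OCc4ccccc4)cc(OCc4ccccc4)cc3O2)cc1
F5 | step 5 | racemic 7-(benzyloxy)-5-hydroxy-2-(4-methoxyphenyl)chroman-4-one | COc1ccc(C2CC(=O)c3c(O)cc(OCc4ccccc4)cc3O2)cc1
F6 | step 5 | (2R)-7-(benzyloxy)-5-hydroxy-2-(4-methoxyphenyl)chroman-4-one | COc1ccc([C@H]2CC(=O)c3c(O)cc(OCc4ccccc4)cc3O2)cc1
F0 | step 7 | none | none
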